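**Retrosynthetic overview**
- Target 14 comes from O7-selective (primary) and O5-selective (stannylene) benzoylation of the oxygenated cyclohexene core, whose C7H2O arises by reduction of a C1 ester.
- The C1=C2 alkene with O3 on the α face comes from a suprafacial 1,3-shift of a tertiary C1 acetate to C3 in a cyclohex-2-ene-1-carboxylate.
- That ester comes from methanolysis of a 2-oxabicyclo[2.2.2]octenone, made by [4+2] addition of 3-hydroxy-2-pyrone (1) to vinylene carbonate (2).
- Feature used: on the carbocycle C1–C6, C7 (on C1) and O4 (on C4) stand 1,4 to each other and can be the two ends of a pyrone lactone bridge, while O5/O6 are a cis pair trans to O4, as left by a cis-dioxygenated dienophile added endo.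
- Ring order: the carbocyclic six-membered ring is the only ring built (step 1); lactone, carbonate, acetonide and stannylene rings are temporary.

Key step: step 1

Numbering and faces: ring atoms C1–C6 and C7 as in the target (C1 bears C7, C2 is the ring CH=); α is the face of O3, O5 and O6 in the target, β is the face of O4.
Assumption: the catalyst used, quinidine- or quinine-derived, is taken to be the one that gives the enantiomer drawn for 3.

**Route**

Step 1
Reactants: 1 3-hydroxy-2H-pyran-2-one; 2 vinylene carbonate
Product: 3 endo bicyclic lactone carbonate (carbocycle C1–C6 bridged on the β face by C7(=O)–O4 between C1 and C4, tertiary OH on C1, C2=C3 double bond, cyclic carbonate on the α oxygens of C5 and C6)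
Conditions: 9-O-(9-phenanthryl)cupreidine or 9-O-(9-phenanthryl)cupreine (10 mol %, the pseudoenantiomer that delivers the drawn configuration), 2 (10 equiv), CH2Cl2, 10 kbar, 25 °C
Reagents that add atoms: none
Why: Proposed new method: the quinuclidine nitrogen of the catalyst deprotonates the 3-hydroxyl of 1, and the pyronate, held as a chiral ion pair, is a HOMO-raised diene that adds through C3 and C6 to 2 (whose carbonyl is hydrogen-bonded to the catalyst 6'-hydroxyl), either as a concerted asynchronous [4+2] or as Michael addition followed by aldol-type closure; the closest known reactions are cinchona-base-catalysed Diels–Alder additions of 3-hydroxy-2-pyrones to enones, maleimides and acrylonitriles and the thermal cycloaddition of 2-pyrones to vinylene carbonate. The carbocyclic six-membered ring is closed by this intermolecular [4+2] through the new C1–C6 and C4–C5 bonds, the pyrone lactone becoming the C7–O4 bridge of a 2-oxabicyclo[2.2.2]oct-5-en-3-one. C5 and C6 are cis because the Z geometry of 2 is retained, their oxygens lie anti to the lactone bridge (hence trans to O4) because the carbonate approaches endo under the diene carbons that become C2=C3, C1 and C4 are tied to each other by the bridge, and the absolute configuration is set by the face of the ion pair left open by the catalyst. The step needs endo and facial selectivity, which the two-point binding (ion pair plus hydrogen bond) should secure, and it needs the weakly electrophilic 2 to react at all, which is helped by its large excess and by pressure.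

Step 2
Reactants: 3 endo bicyclic lactone carbonate
Product: 4 methyl 1α,4β,5α,6α-tetrahydroxycyclohex-2-ene-1β-carboxylate
Conditions: K2CO3 (0.2 equiv), MeOH, 0 → 25 °C; then acidic ion-exchange resin, filter
Reagents that add atoms: methanol, CO
Why: Base-catalysed transesterification (methanolysis) opens the strained bridged lactone to the methyl ester, freeing O4–H, and cleaves the cyclic carbonate to dimethyl carbonate, with no ring C–O bond broken so every stereocentre is kept.

Step 3
Reactants: 4 methyl 1α,4β,5α,6α-tetrahydroxycyclohex-2-ene-1β-carboxylate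
Product: 5 5,6-O-isopropylidene ketal of 4 (O1–H and O4–H free)
Conditions: Me2C(OMe)2, CSA (5 mol %), acetone, 25 °C; Et3N quench
Reagents that add atoms: 2,2-dimethoxypropane, COC(C)(C)OC
Why: Acid-catalysed acetonide formation (transketalisation) should take the only cis pair of secondary hydroxyls, O5/O6, since the tertiary O1–H is hindered and deactivated by the ester and O4 is trans to O5.

Step 4
Reactants: 5 5,6-O-isopropylidene ketal of 4
Product: 6 4-O-tert-butyldimethylsilyl ether of 5 (O1–H free)
Conditions: TBSCl (1.2 equiv), imidazole, DMF, 25 °C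
Reagents that add atoms: tert-butyldimethylsilyl chloride, CC(C)(C)[Si](C)(C)Cl
Why: Silyl ether formation occurs at the secondary allylic O4–H while the tertiary α-hydroxy ester O1–H does not react, and the non-participating silyl group keeps a second allylic ester out of step 6.

Step 5
Reactants: 6 4-O-tert-butyldimethylsilyl ether of 5
Product: 7 1-O-acetate of 6 (tertiary allylic acetate on the α face of C1)
Conditions: Ac2O (5 equiv), Et3N, DMAP (0.5 equiv), CH2Cl2, 40 °C
Reagents that add atoms: acetic anhydride, CC(=O)OC(C)=O
Why: DMAP-catalysed acylation of the tertiary alcohol installs the ester that will migrate, and C1 keeps its configuration because only the O–H bond reacts.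

Step 6
Reactants: 7 1-O-acetate of 6
Product: 8 methyl 3α-acetoxy-4β-(tert-butyldimethylsilyloxy)-5α,6α-(isopropylidenedioxy)cyclohex-1-ene-1-carboxylate
Conditions: PdCl2(MeCN)2 (10 mol %), dry THF, 25 → 50 °C
Reagents that add atoms: none
Why: Palladium-catalysed [3,3] allylic ester transposition (cyclisation-induced rearrangement): divalent palladium binds the C2=C3 alkene on the β face, the acetate carbonyl oxygen adds to C3 on the α face through a six-membered acetoxonium intermediate and the C1–O bond then breaks, so O3 arrives suprafacially on the α face (cis to O5/O6, trans to O4) and the alkene moves into conjugation with the ester, which drives the shift.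

Step 7
Reactants: 8 methyl 3α-acetoxy-4β-(tert-butyldimethylsilyloxy)-5α,6α-(isopropylidenedioxy)cyclohex-1-ene-1-carboxylate
Product: 9 1-(hydroxymethyl)-3α-hydroxy-4β-(tert-butyldimethylsilyloxy)-5α,6α-(isopropylidenedioxy)cyclohex-1-ene (O7–H and O3–H free)
Conditions: iBu2AlH (6 equiv), CH2Cl2, −78 → −30 °C; aq. potassium sodium tartrate (KNaC4H4O6)
Reagents that add atoms: none
Why: Hydride reduction with iBu2AlH converts the enoate by 1,2-reduction into the allylic alcohol C7H2OH and cleaves the acetate in the same operation, while the silyl ether and acetonide are inert.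

Step 8
Reactants: 9 diol with O7–H and O3–H free; 10 benzoyl chloride
Product: 11 7-O-benzoate of 9 (O3–H free)
Conditions: 10 (1.05 equiv), pyridine, CH2Cl2, −40 → 0 °C
Reagents that add atoms: benzoyl chloride (10), O=C(Cl)c1ccccc1
Why: Selective acylation (esterification) of the primary allylic hydroxyl: with one equivalent of acid chloride at low temperature O7–H should react ahead of the secondary O3–H, which is flanked by the silyl ether.

Step 9
Reactants: 11 7-O-benzoate of 9
Product: 12 [(3S,4R,5R,6R)-3,4,5,6-tetrahydroxycyclohex-1-en-1-yl]methyl benzoate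
Conditions: aq. HCl (2 M)/THF (1:2), 25 °C
Reagents that add atoms: none
Why: Acid hydrolysis removes the isopropylidene ketal and the silyl ether in one operation under conditions that leave the benzoate and the ring C–O bonds untouched.

Step 10
Reactants: 12 [(3S,4R,5R,6R)-3,4,5,6-tetrahydroxycyclohex-1-en-1-yl]methyl benzoate; 10 benzoyl chloride
Product: 14 [(3S,4R,5R,6R)-5-(benzoyloxy)-3,4,6-trihydroxycyclohex-1-en-1-yl]methyl benzoate (target), via 5,6-O-dibutylstannylene acetal 13 (not isolated)
Conditions: Bu2SnO (1.05 equiv), MeOH, reflux; evaporate; then 10 (1.05 equiv), 1,4-dioxane, 10 → 25 °C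
Reagents that add atoms: benzoyl chloride (10), O=C(Cl)c1ccccc1
Why: Stannylene-acetal-directed regioselective acylation: Bu2SnO should form the five-membered stannylene across the only cis-1,2-diol (O5/O6), and benzoyl chloride then acylates its equatorial oxygen O5, as in the benzoylation of manno-type cis-diols, and not the pseudoaxial O6 (held axial by allylic strain from the C1 substituent) or the unactivated O3 and O4.

**Compound list**
1 | 3-hydroxy-2H-pyran-2-one | O=C1OC=CC=C1O | starting material
2 | vinylene carbonate (1,3-dioxol-2-one) | O=C1OC=CO1 | starting material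
3 | endo bicyclic lactone carbonate (β lactone bridge C7(=O)–O4, C1–OH, α carbonate on C5/C6) | O[C@]1(C(=O)O2)C=C[C@@H]2[C@@H]3OC(=O)O[C@H]13 | intermediate
4 | methyl 1α,4β,5α,6α-tetrahydroxycyclohex-2-ene-1β-carboxylate | COC(=O)[C@@]1(O)C=C[C@@H](O)[C@H](O)[C@@H]1O | intermediate
5 | 5,6-O-isopropylidene ketal of 4 | COC(=O)[C@@]1(O)C=C[C@@H](O)[C@@H]2OC(C)(C)O[C@H]12 | intermediate
6 | 4-O-tert-butyldimethylsilyl ether of 5 | COC(=O)[C@@]1(O)C=C[C@@H](O[Si](C)(C)C(C)(C)C)[C@@H]2OC(C)(C)O[C@H]12 | intermediate
7 | 1-O-acetate of 6 | COC(=O)[C@@]1(OC(C)=O)C=C[C@@H](O[Si](C)(C)C(C)(C)C)[C@@H]2OC(C)(C)O[C@H]12 | intermediate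
8 | methyl 3α-acetoxy-4β-(tert-butyldimethylsilyloxy)-5α,6α-(isopropylidenedioxy)cyclohex-1-ene-1-carboxylate | COC(=O)C1=C[C@H](OC(C)=O)[C@@H](O[Si](C)(C)C(C)(C)C)[C@@H]2OC(C)(C)O[C@H]12 | intermediate
9 | 1-(hydroxymethyl)-3α-hydroxy-4β-(tert-butyldimethylsilyloxy)-5α,6α-(isopropylidenedioxy)cyclohex-1-ene | OCC1=C[C@H](O)[C@@H](O[Si](C)(C)C(C)(C)C)[C@@H]2OC(C)(C)O[C@H]12 | intermediate
10 | benzoyl chloride | O=C(Cl)c1ccccc1 | starting material
11 | 7-O-benzoate of 9 | O=C(OCC1=C[C@H](O)[C@@H](O[Si](C)(C)C(C)(C)C)[C@@H]2OC(C)(C)O[C@H]12)c1ccccc1 | intermediate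
12 | [(3S,4R,5R,6R)-3,4,5,6-tetrahydroxycyclohex-1-en-1-yl]methyl benzoate | O=C(OCC1=C[C@H](O)[C@@H](O)[C@H](O)[C@@H]1O)c1ccccc1 | intermediate
13 | 5,6-O-dibutylstannylene acetal of 12 | O=C(OCC1=C[C@H](O)[C@@H](O)[C@@H]2O[Sn](CCCC)(CCCC)O[C@H]12)c1ccccc1 | intermediate (not isolated)
14 | [(3S,4R,5R,6R)-5-(benzoyloxy)-3,4,6-trihydroxycyclohex-1-en-1-yl]methyl benzoate | O=C(OCC1=C[C@H](O)[C@@H](O)[C@H](OC(=O)c2ccccc2)[C@@H]1O)c1ccccc1 | target

**Step count**
Total: 10 steps. Longest linear sequence: 10 steps from 1 (2 and 10 are purchased and added along the line).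

**Steps most likely to fail**

Step 1 (proposed new method). The pyronate may not engage the electron-neutral alkene, it may attack the carbonate carbonyl of 2 instead (O-acylation with ring opening), or the endo and facial selectivity may be poor. The fallback sets out from 1. Acylation with (−)-menthyl chloroformate and Et3N in CH2Cl2 should give the menthyl pyronyl carbonate F1. Its uncatalysed Diels–Alder reaction with neat 2 at 12 kbar and 50 °C, a known reaction type for 2-pyrones and vinylene carbonate, should give the endo adducts as two diastereomers. The one with the configuration of 3, the bridgehead menthyl carbonate F2, is separated by crystallisation or chromatography. K2CO3 in MeOH then cleaves the lactone and both carbonates, and the route is rejoined at 4.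

Step 6. The shift needs the half-chair in which the C1 acetate is pseudoaxial, and this places O5 axial on the same face. Closure to the acetoxonium intermediate may therefore be slow, which leaves time for Lewis-acid-induced loss of acetic acid or cleavage of the silyl ether and ketal. The fallback sets out from 6. Hydroxyl-directed epoxidation with VO(acac)2 (cat.) and tBuOOH in CH2Cl2 should give the 2α,3α-epoxy alcohol F3, syn to O1–H. Acetylation (Ac2O, Et3N, DMAP) gives the α-acetoxy epoxy ester F4. SmI2 with HMPA in THF at −78 °C should cleave the C1–OAc bond reductively, and the samarium enolate opens the adjacent epoxide to the 3α-hydroxy enoate F5. Reduction with iBu2AlH as in step 7 returns to the route at 9.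

Step 10. A stannylene may also form across the trans O3/O4 diol and lead to acylation at O3 or O4, or over-benzoylation and acyl migration may blur the regiochemistry. The fallback sets out from 11 and protects the competing hydroxyls. TBSOTf and 2,6-lutidine in CH2Cl2 at −40 °C give the 3,4-bis-silyl ether F6. CeCl3·7H2O and oxalic acid in MeCN should cleave the ketal without touching the silyl ethers, giving the 5,6-diol F7. Benzoylation (10, pyridine, CH2Cl2, −30 °C) at the equatorial O5, in preference to the hindered pseudoaxial allylic O6, gives the 5,7-dibenzoate F8. HF·pyridine in THF removes both silyl ethers and returns to the route at 14.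

**Further compounds**
F1 | step 1 | (1R,2S,5R)-menthyl 2-oxo-2H-pyran-3-yl carbonate | CC(C)[C@@H]1CC[C@@H](C)C[C@H]1OC(=O)OC1=CC=COC1=O
F2 | step 1 | 1-O-[(1R,2S,5R)-menthyloxycarbonyl] derivative of 3 | CC(C)[C@@H]4CC[C@@H](C)C[C@H]4OC(=O)O[C@]1(C(=O)O2)C=C[C@@H]2[C@@H]3OC(=O)O[C@H]13
F3 | step 6 | 2α,3α-epoxide of 6 | COC(=O)[C@@]1(O)[C@@H]3O[C@@H]3[C@@H](O[Si](C)(C)C(C)(C)C)[C@@H]2OC(C)(C)O[C@H]12
F4 | step 6 | 1-O-acetate of F3 | COC(=O)[C@@]1(OC(C)=O)[C@@H]3O[C@@H]3[C@@H](O[Si](C)(C)C(C)(C)C)[C@@H]2OC(C)(C)O[C@H]12
F5 | step 6 | methyl 3α-hydroxy-4β-(tert-butyldimethylsilyloxy)-5α,6α-(isopropylidenedioxy)cyclohex-1-ene-1-carboxylate | COC(=O)C1=C[C@H](O)[C@@H](O[Si](C)(C)C(C)(C)C)[C@@H]2OC(C)(C)O[C@H]12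
F6 | step 10 | 3-O-tert-butyldimethylsilyl ether of 11 | O=C(OCC1=C[C@H](O[Si](C)(C)C(C)(C)C)[C@@H](O[Si](C)(C)C(C)(C)C)[C@@H]2OC(C)(C)O[C@H]12)c1ccccc1
F7 | step 10 | 3,4-bis-O-tert-butyldimethylsilyl ether of 12 (O5–H and O6–H free) | O=C(OCC1=C[C@H](O[Si](C)(C)C(C)(C)C)[C@@H](O[Si](C)(C)C(C)(C)C)[C@H](O)[C@@H]1O)c1ccccc1
F8 | step 10 | 3,4-bis-O-tert-butyldimethylsilyl ether of 14 | O=C(OCC1=C[C@H](O[Si](C)(C)C(C)(C)C)[C@@H](O[Si](C)(C)C(C)(C)C)[C@H](OC(=O)c2ccccc2)[C@@H]1O)c1ccccc1
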